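The quinone ring is built around the intact all-E octaprenyl chain. With the naphthoquinone numbered so that C2 carries methyl, C3 the chain and C4 is the carbonyl beside C3, the precursor is an acyclic α-diazoketone in which the future C4 is a ketone carbon flanked by C2 (in an α-methylstyryl group) and the diazo carbon C3. Light shifts C2 from C4 to C3 (Wolff rearrangement, C2–C3 bond); the freed ketene carbon C4 then closes onto the phenyl ortho carbon C4a (6π-electrocyclization, C4–C4a bond). The step exploits the contiguous C4a–C4–C3–C2 array of the quinone ring; C1 enters as CH and is oxygenated last.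

Key step: step 11

Assumption: all-E-octaprenol is not treated as a catalogue compound, so the C40 chain is assembled from commercial (2E,6E,10E)-geranylgeraniol; (E)-3-methyl-4-phenylbut-3-en-2-one is purchased.

Short names used below: geranylgeranyl = (2E,6E,10E)-3,7,11,15-tetramethylhexadeca-2,6,10,14-tetraen-1-yl; (all-E)-octaprenyl = (2E,6E,10E,14E,18E,22E,26E)-3,7,11,15,19,23,27,31-octamethyldotriaconta-2,6,10,14,18,22,26,30-octaen-1-yl.

Step 1
Reactants: 1 (2E,6E,10E)-geranylgeraniol
Product: 2 benzyl (2E,6E,10E)-geranylgeranyl ether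
Conditions: NaH, BnBr, Bu4NI (cat.), THF, 0 °C to 20 °C
Reagents that add atoms: benzyl bromide, BrCc1ccccc1
Why: Williamson etherification of the primary allylic alkoxide; the benzyl ether deactivates the proximal olefin towards step 2 and is later removed together with the sulfone in step 7.

Step 2
Reactants: 2 benzyl (2E,6E,10E)-geranylgeranyl ether
Product: 3 (2E,6E,10E,14E)-16-(benzyloxy)-2,6,10,14-tetramethylhexadeca-2,6,10,14-tetraen-1-ol
Conditions: SeO2 (0.1 equiv), t-BuOOH (2 equiv), salicylic acid (0.1 equiv), CH2Cl2, 0 °C to 20 °C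
Reagents that add atoms: tert-butyl hydroperoxide, CC(C)(C)OO
Why: Riley-type allylic oxidation (ene reaction, then [2,3]-sigmatropic shift) should attack the most electron-rich and least hindered terminal olefin and hydroxylate the methyl group trans to the chain, so the cyclic mechanism sets the new olefin as E.

Step 3
Reactants: 3 (2E,6E,10E,14E)-16-(benzyloxy)-2,6,10,14-tetramethylhexadeca-2,6,10,14-tetraen-1-ol
Product: 4 benzyl (2E,6E,10E,14E)-16-bromo-3,7,11,15-tetramethylhexadeca-2,6,10,14-tetraen-1-yl ether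
Conditions: CBr4, PPh3, CH2Cl2, −20 °C to 0 °C
Reagents that add atoms: carbon tetrabromide, BrC(Br)(Br)Br
Why: Appel bromination: bromide displaces the oxyphosphonium group by SN2 at the primary allylic carbon under neutral conditions, without allylic transposition or loss of olefin geometry.

Step 4
Reactants: 1 (2E,6E,10E)-geranylgeraniol
Product: 5 (2E,6E,10E)-geranylgeranyl bromide
Conditions: PBr3 (0.4 equiv), Et2O, −10 °C
Reagents that add atoms: phosphorus tribromide, BrP(Br)Br
Why: Low-temperature PBr3 bromination of a primary allylic alcohol proceeds by SN2 on the phosphite ester and keeps the 2E olefin.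

Step 5
Reactants: 5 (2E,6E,10E)-geranylgeranyl bromide
Product: 6 (2E,6E,10E)-geranylgeranyl phenyl sulfone
Conditions: PhSO2Na, DMF, 20 °C
Reagents that add atoms: sodium benzenesulfinate, [Na+].[O-]S(=O)c1ccccc1
Why: S-alkylation of the sulfinate by the primary allylic bromide (SN2) gives the allylic sulfone that will stabilise the carbanion for chain coupling.

Step 6
Reactants: 6 (2E,6E,10E)-geranylgeranyl phenyl sulfone and 4 benzyl (2E,6E,10E,14E)-16-bromo-3,7,11,15-tetramethylhexadeca-2,6,10,14-tetraen-1-yl ether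
Product: 7 benzyl (2E,6E,10E,14E,18E,22E,26E)-17-(phenylsulfonyl)-3,7,11,15,19,23,27,31-octamethyldotriaconta-2,6,10,14,18,22,26,30-octaen-1-yl ether
Conditions: n-BuLi, THF/DMPU, −78 °C; then 4, −78 °C to −20 °C
Reagents that add atoms: none
Why: Biellmann coupling: the α-sulfonyl allyl carbanion is alkylated at its α-carbon by the primary allylic bromide (SN2), joining two C20 units head to tail without touching any olefin; the sulfone-bearing stereocentre forms racemic and is erased in step 7.

Step 7
Reactants: 7 benzyl (2E,6E,10E,14E,18E,22E,26E)-17-(phenylsulfonyl)-3,7,11,15,19,23,27,31-octamethyldotriaconta-2,6,10,14,18,22,26,30-octaen-1-yl ether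
Product: 8 (all-E)-octaprenol
Conditions: Li, EtNH2/THF, −78 °C; then NH4Cl
Reagents that add atoms: none
Why: Dissolving-metal reduction cleaves the allylic C–S bond (the allyl anion is protonated at its less substituted terminus, which keeps the E-trisubstituted olefin in place) and the benzylic C–O bond in the same operation.

Step 8
Reactants: 8 (all-E)-octaprenol
Product: 9 (all-E)-octaprenyl bromide
Conditions: PBr3 (0.4 equiv), Et2O/hexane, −10 °C
Reagents that add atoms: phosphorus tribromide, BrP(Br)Br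
Why: Low-temperature PBr3 bromination of the primary allylic alcohol (SN2) keeps the 2E olefin, as in step 4.

Step 9
Reactants: 10 (E)-3-methyl-4-phenylbut-3-en-2-one (2.5 equiv) and 9 (all-E)-octaprenyl bromide
Product: 11 (1E,6E,10E,14E,18E,22E,26E,30E)-2,7,11,15,19,23,27,31,35-nonamethyl-1-phenylhexatriaconta-1,6,10,14,18,22,26,30,34-nonaen-3-one
Conditions: LiN(i-Pr)2, THF, −78 °C; then 9, DMPU, −78 °C to −30 °C
Reagents that add atoms: none
Why: Kinetic deprotonation of the methyl ketone gives the cross-conjugated α′-enolate, which is alkylated (SN2) by the primary allylic bromide with retention of the 2E olefin; the excess of cheap enolate should suppress dialkylation.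

Step 10
Reactants: 11 (1E,6E,10E,14E,18E,22E,26E,30E)-2,7,11,15,19,23,27,31,35-nonamethyl-1-phenylhexatriaconta-1,6,10,14,18,22,26,30,34-nonaen-3-one
Product: 13 4-diazo derivative of ketone 11, via trifluoroacetyl diketone 12 (not isolated)
Conditions: LiN(SiMe3)2, THF, −78 °C; CF3CO2CH2CF3, −78 °C; aq. HCl wash; then MsN3, Et3N, H2O (1 equiv), MeCN, 20 °C
Reagents that add atoms: methanesulfonyl azide, CS(=O)(=O)N=[N+]=[N-]; 2,2,2-trifluoroethyl trifluoroacetate, O=C(OCC(F)(F)F)C(F)(F)F (its CF3CO group is present in 12 only)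
Why: Detrifluoroacetylative (Regitz-type deacylative) diazo transfer: Claisen trifluoroacetylation activates the α′-carbon, and the sulfonyl azide adduct fragments with loss of the trifluoroacetyl group as the N-acylsulfonamide, leaving the α-diazoketone.

Step 11
Reactants: 13 4-diazo derivative of ketone 11
Product: 18 3-methyl-2-[(all-E)-octaprenyl]naphthalen-1-ol, via E-vinylketene 14 (not isolated), via cyclobutenone 15 (not isolated), via Z-vinylketene 16 (not isolated), via dienone 17 (not isolated)
Conditions: hν (365 nm), degassed toluene (0.01 M), 20 °C; then 110 °C in the same flask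
Reagents that add atoms: none
Why: Irradiation expels N2 from 13 and the α-methylstyryl carbon migrates from the carbonyl carbon to the diazo carbon (photochemical Wolff rearrangement), which creates the C2–C3 bond of the quinone ring and turns the former ketone carbon into the ketene carbon of 14. Because 14 carries phenyl trans to the ketene, it closes reversibly (conrotatory 4π) to cyclobutenone 15, and on heating 15 reopens with phenyl inward to 16. In 16 the ketene carbon bonds to an ortho carbon of the phenyl ring by a thermally allowed disrotatory 6π-electrocyclization (the C4–C4a bond), closing the six-membered ring as dienone 17, which tautomerises to naphthol 18. The closest known reaction types are the Wolff rearrangement and vinylketene electrocyclization sequence of the Danheiser benzannulation and the thermal rearrangement of 4-arylcyclobutenones to 1-naphthols. The sp3 centres of 15 and 17 are transient, so no stereocentre has to be controlled. The step needs the Wolff shift to outrun a 1,2-hydrogen shift of the ketocarbene; direct irradiation of the s-Z conformer (loss of N2 concerted with migration of the sp2 carbon, the only substituent on the carbonyl) should favour it, and the two ortho positions of the phenyl ring are equivalent, so the ring closure has no regiochemical issue.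

Step 12
Reactants: 18 3-methyl-2-[(all-E)-octaprenyl]naphthalen-1-ol
Product: 19 menaquinone-8
Conditions: Co(salen) [C16H14CoN2O2] (0.1 equiv), O2 (1 atm), DMF/CH2Cl2, 20 °C
Reagents that add atoms: dioxygen, O=O
Why: Oxygenation catalysed by the salen complex of divalent cobalt: the naphthoxyl radical is trapped by the cobalt superoxo species at the free para position (the future C1 carbonyl; the ortho position is blocked by the chain), and the peroxide collapses to the 1,4-quinone while the isolated trisubstituted olefins stay untouched.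

Compound list
1 | (2E,6E,10E)-geranylgeraniol | CC(C)=CCC/C(C)=C/CC/C(C)=C/CC/C(C)=C/CO | starting material
2 | benzyl (2E,6E,10E)-geranylgeranyl ether | CC(C)=CCC/C(C)=C/CC/C(C)=C/CC/C(C)=C/COCc1ccccc1 | intermediate
3 | (2E,6E,10E,14E)-16-(benzyloxy)-2,6,10,14-tetramethylhexadeca-2,6,10,14-tetraen-1-ol | OC/C(C)=C/CC/C(C)=C/CC/C(C)=C/CC/C(C)=C/COCc1ccccc1 | intermediate
4 | benzyl (2E,6E,10E,14E)-16-bromo-3,7,11,15-tetramethylhexadeca-2,6,10,14-tetraen-1-yl ether | BrC/C(C)=C/CC/C(C)=C/CC/C(C)=C/CC/C(C)=C/COCc1ccccc1 | intermediate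
5 | (2E,6E,10E)-geranylgeranyl bromide | CC(C)=CCC/C(C)=C/CC/C(C)=C/CC/C(C)=C/CBr | intermediate
6 | (2E,6E,10E)-geranylgeranyl phenyl sulfone | CC(C)=CCC/C(C)=C/CC/C(C)=C/CC/C(C)=C/CS(=O)(=O)c1ccccc1 | intermediate
7 | benzyl (2E,6E,10E,14E,18E,22E,26E)-17-(phenylsulfonyl)-3,7,11,15,19,23,27,31-octamethyldotriaconta-2,6,10,14,18,22,26,30-octaen-1-yl ether (racemic at C17) | CC(C)=CCC/C(C)=C/CC/C(C)=C/CC/C(C)=C/C(S(=O)(=O)c1ccccc1)C/C(C)=C/CC/C(C)=C/CC/C(C)=C/CC/C(C)=C/COCc1ccccc1 | intermediate
8 | (all-E)-octaprenol | CC(C)=CCC/C(C)=C/CC/C(C)=C/CC/C(C)=C/CC/C(C)=C/CC/C(C)=C/CC/C(C)=C/CC/C(C)=C/CO | intermediate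
9 | (all-E)-octaprenyl bromide | CC(C)=CCC/C(C)=C/CC/C(C)=C/CC/C(C)=C/CC/C(C)=C/CC/C(C)=C/CC/C(C)=C/CC/C(C)=C/CBr | intermediate
10 | (E)-3-methyl-4-phenylbut-3-en-2-one | CC(=O)/C(C)=C/c1ccccc1 | starting material
11 | (1E,6E,10E,14E,18E,22E,26E,30E)-2,7,11,15,19,23,27,31,35-nonamethyl-1-phenylhexatriaconta-1,6,10,14,18,22,26,30,34-nonaen-3-one | CC(C)=CCC/C(C)=C/CC/C(C)=C/CC/C(C)=C/CC/C(C)=C/CC/C(C)=C/CC/C(C)=C/CC/C(C)=C/CCC(=O)/C(C)=C/c1ccccc1 | intermediate
12 | 4-(trifluoroacetyl) derivative of ketone 11 (racemic, crude) | CC(C)=CCC/C(C)=C/CC/C(C)=C/CC/C(C)=C/CC/C(C)=C/CC/C(C)=C/CC/C(C)=C/CC/C(C)=C/CC(C(=O)C(F)(F)F)C(=O)/C(C)=C/c1ccccc1 | intermediate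
13 | (1E,6E,10E,14E,18E,22E,26E,30E)-4-diazo-2,7,11,15,19,23,27,31,35-nonamethyl-1-phenylhexatriaconta-1,6,10,14,18,22,26,30,34-nonaen-3-one | CC(C)=CCC/C(C)=C/CC/C(C)=C/CC/C(C)=C/CC/C(C)=C/CC/C(C)=C/CC/C(C)=C/CC/C(C)=C/CC(=[N+]=[N-])C(=O)/C(C)=C/c1ccccc1 | intermediate
14 | (3E)-3-methyl-2-[(all-E)-octaprenyl]-4-phenylbuta-1,3-dien-1-one | CC(C)=CCC/C(C)=C/CC/C(C)=C/CC/C(C)=C/CC/C(C)=C/CC/C(C)=C/CC/C(C)=C/CC/C(C)=C/CC(=C=O)/C(C)=C/c1ccccc1 | intermediate
15 | 3-methyl-2-[(all-E)-octaprenyl]-4-phenylcyclobut-2-en-1-one (racemic) | CC(C)=CCC/C(C)=C/CC/C(C)=C/CC/C(C)=C/CC/C(C)=C/CC/C(C)=C/CC/C(C)=C/CC/C(C)=C/CC1=C(C)C(c2ccccc2)C1=O | intermediate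
16 | (3Z)-3-methyl-2-[(all-E)-octaprenyl]-4-phenylbuta-1,3-dien-1-one | CC(C)=CCC/C(C)=C/CC/C(C)=C/CC/C(C)=C/CC/C(C)=C/CC/C(C)=C/CC/C(C)=C/CC/C(C)=C/CC(=C=O)/C(C)=C\c1ccccc1 | intermediate
17 | 3-methyl-2-[(all-E)-octaprenyl]naphthalen-1(8aH)-one (racemic) | CC(C)=CCC/C(C)=C/CC/C(C)=C/CC/C(C)=C/CC/C(C)=C/CC/C(C)=C/CC/C(C)=C/CC/C(C)=C/CC1=C(C)C=C2C=CC=CC2C1=O | intermediate
18 | 3-methyl-2-[(all-E)-octaprenyl]naphthalen-1-ol | CC(C)=CCC/C(C)=C/CC/C(C)=C/CC/C(C)=C/CC/C(C)=C/CC/C(C)=C/CC/C(C)=C/CC/C(C)=C/Cc1c(C)cc2ccccc2c1O | intermediate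
19 | menaquinone-8, 2-methyl-3-[(all-E)-octaprenyl]naphthalene-1,4-dione | CC(C)=CCC/C(C)=C/CC/C(C)=C/CC/C(C)=C/CC/C(C)=C/CC/C(C)=C/CC/C(C)=C/CC/C(C)=C/CC1=C(C)C(=O)c2ccccc2C1=O | target

Total step count: 12. Longest linear sequence: 10 steps (1, 2, 3, 6, 7, 8, 9, 10, 11, 12).

Steps most likely to fail

Step 11. A 1,2-hydrogen shift from the allylic CH2 to the photogenerated ketocarbene may outrun the Wolff shift and give a cross-conjugated trienone, and the ketene may dimerise if the phenyl-inward ring opening is slow. The fallback sets out from enone 10 and bromide 9 and comes back at naphthol 18. Enone 10 is put through the same detrifluoroacetylative diazo transfer (LiN(SiMe3)2, CF3CO2CH2CF3; MsN3, Et3N) via (E)-1,1,1-trifluoro-5-methyl-6-phenylhex-5-ene-2,4-dione F1 to the terminal diazoketone (E)-1-diazo-3-methyl-4-phenylbut-3-en-2-one F2. Its diazo carbon has no neighbouring C–H, so only the Wolff shift is open. Irradiation and heating as in step 11 should give 3-methylnaphthalen-1-ol F3, still forming the C2–C3 and C4–C4a bonds in one operation. The sodium naphthoxide of F3 (NaH, toluene, 20 °C) is then C-alkylated at the ortho position between the oxygen and the methyl group with bromide 9 (ortho-allylation of a phenoxide contact ion pair in a non-polar solvent, SN2, 2E retained), which gives 18 before step 12.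

Step 10. C-trifluoroacetylation of the hindered secondary enolate may stay incomplete (O-acylation, proton return), or the trifluoroacetyl group may be lost by retro-Claisen cleavage before diazo transfer, returning 11. The fallback sets out from enone 10 and bromide 9 and comes back at diazoketone 13, bypassing steps 9 and 10. Enone 10 is acetylated at its methyl group (NaH, EtOAc, THF, Claisen condensation) to (E)-5-methyl-6-phenylhex-5-ene-2,4-dione F4. Its soft enolate (K2CO3, acetone) is monoalkylated at the central carbon with bromide 9 to (E)-5-methyl-3-[(all-E)-octaprenyl]-6-phenylhex-5-ene-2,4-dione F5. Deacetylative diazo transfer (4-acetamidobenzenesulfonyl azide, DBU, MeCN, 0 °C) should then cleave the more electrophilic, non-conjugated acetyl group and deliver 13.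

Step 2. Allylic oxidation may also occur at the internal trisubstituted olefins, and over-oxidation to the enal may lower the site selectivity. The fallback sets out from ether 2 and comes back at alcohol 3. NBS in aqueous THF at 0 °C converts the most exposed terminal olefin of 2 into the bromohydrin (6E,10E,14E)-16-(benzyloxy)-3-bromo-2,6,10,14-tetramethylhexadeca-6,10,14-trien-2-ol F6. K2CO3 in MeOH closes it to benzyl (2E,6E,10E)-14,15-epoxygeranylgeranyl ether F7, and H5IO6 cleaves F7 to (4E,8E,12E)-14-(benzyloxy)-4,8,12-trimethyltetradeca-4,8,12-trienal F8. A Wittig reaction with the stabilised ylide Ph3P=C(CH3)CO2Et rebuilds the terminal olefin E-selectively as ethyl (2E,6E,10E,14E)-16-(benzyloxy)-2,6,10,14-tetramethylhexadeca-2,6,10,14-tetraenoate F9, and i-Bu2AlH at −78 °C reduces F9 to 3.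

Further compounds
F1 | step 11 | (E)-1,1,1-trifluoro-5-methyl-6-phenylhex-5-ene-2,4-dione | O=C(CC(=O)C(F)(F)F)/C(C)=C/c1ccccc1
F2 | step 11 | (E)-1-diazo-3-methyl-4-phenylbut-3-en-2-one | [N-]=[N+]=CC(=O)/C(C)=C/c1ccccc1
F3 | step 11 | 3-methylnaphthalen-1-ol | Cc1cc(O)c2ccccc2c1
F4 | step 10 | (E)-5-methyl-6-phenylhex-5-ene-2,4-dione | CC(=O)CC(=O)/C(C)=C/c1ccccc1
F5 | step 10 | (E)-5-methyl-3-[(all-E)-octaprenyl]-6-phenylhex-5-ene-2,4-dione (racemic) | CC(C)=CCC/C(C)=C/CC/C(C)=C/CC/C(C)=C/CC/C(C)=C/CC/C(C)=C/CC/C(C)=C/CC/C(C)=C/CC(C(C)=O)C(=O)/C(C)=C/c1ccccc1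
F6 | step 2 | (6E,10E,14E)-16-(benzyloxy)-3-bromo-2,6,10,14-tetramethylhexadeca-6,10,14-trien-2-ol (racemic) | CC(C)(O)C(Br)CC/C(C)=C/CC/C(C)=C/CC/C(C)=C/COCc1ccccc1
F7 | step 2 | benzyl (2E,6E,10E)-14,15-epoxygeranylgeranyl ether (racemic) | CC1(C)OC1CC/C(C)=C/CC/C(C)=C/CC/C(C)=C/COCc1ccccc1
F8 | step 2 | (4E,8E,12E)-14-(benzyloxy)-4,8,12-trimethyltetradeca-4,8,12-trienal | O=CCC/C(C)=C/CC/C(C)=C/CC/C(C)=C/COCc1ccccc1
F9 | step 2 | ethyl (2E,6E,10E,14E)-16-(benzyloxy)-2,6,10,14-tetramethylhexadeca-2,6,10,14-tetraenoate | CCOC(=O)/C(C)=C/CC/C(C)=C/CC/C(C)=C/CC/C(C)=C/COCc1ccccc1
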